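The readings stem from a simulated flask on assumed constants; scatter was added.

How much ring can this flask hold at its best, and when?

- the best time, 15 d at the latest, for ring
- the amount of ring, in percent of the solid substrate charged, at that time
- earliest time at which at least nineteen twentieths of that best amount are there, in d
- latest time at which they still are, in d

| flask | solid substrate | activator | capture agent | remark | time |
|---|---|---|---|---|---|
| Monday's | 0.050 M | 0.025 M (fed, over 25 h) | 2.5 mM | run made earlier; the fed solution adds 0.20 times the starting volume |  |
| Saturday's | 0.050 M | 0.10 M (fed, over 25 h) | 2.5 mM | run made earlier; the fed solution adds 0.20 times the starting volume |  |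
| Friday's | 0.075 M | 0.050 M (fed, over 25 h) | 2.5 mM | run made earlier; the fed solution adds 0.20 times the starting volume |  |
| flask | 0.050 M | 0.0500 M (fed, over 25 h) | 2.50 mM | the fed solution adds 0.20 times the starting volume | 15 d |

- percentages count the solid substrate that a species holds: one open dimer counts as two
- every charge counts on the volume at the start, and the solution that is fed holds the whole dose
- solid, in amounts per volume of the solution: solid substrate
- what was read earlier has a scatter of 2 percentage points, one standard deviation
- reactions considered so far: solid substrate <-> starting material; capture agent + activated form -> trapped intermediate; ring -> over-reaction product; activated form -> ring; starting material + activated form -> open dimer; starting material + activator -> activated form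
- at the start none of the solid substrate is in solution

| run | time / d | ring / % | solid substrate / % |
|---|---|---|---|
| Monday's | 1.04 | 5 | 80 |
| Monday's | 2.08 | 2 | 62 |
| Monday's | 4.00 | 7 | 41 |
| Monday's | 8.00 | 8 | 15 |
| Monday's | 15.0 | 2 | 5 |
| Saturday's | 1.04 | 5 | 76 |
| Saturday's | 2.08 | 18 | 51 |
| Saturday's | 4.00 | 29 | 13 |
| Saturday's | 8.00 | 8 | 0 |
| Saturday's | 15.0 | 3 | 0 |
| Friday's | 1.04 | 0 | 83 |
| Friday's | 2.08 | 8 | 68 |
| Friday's | 4.00 | 8 | 51 |
| Friday's | 8.00 | 7 | 21 |
| Friday's | 15.0 | 0 | 5 |

(each reading ± 2 percentage points)

The row at 4.00 d is read in each table. There Saturday's ring is at its top, 29 %, Friday's 8 % equals its top, and Monday's 7 % stands within the scatter of 2 percentage points of its 8 %. From Monday's to Saturday's, on equal solid substrate, c_activator grows by a factor of 4.00 and the ring reading by 4.14. So, between these two runs, the ring reading follows activator. Friday's percentage is of a larger charge, so it has to be turned into a concentration: c_ring is 6.00 mM.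

Dividing c_ring by the activator charged gives 0.140 for Monday's, 0.145 for Saturday's and 0.120 for Friday's. Their mean, 0.135, is the ring yield per activator: c_ring near its top over c_activator charged. It is a reading and carries the scatter.

My own reckoning for the flask multiplies this yield by 0.0500 M of activator, which gives 6.75 mM of ring, or 13.5 % of the 0.050 M solid substrate.

The forecast says 14 % at 3.8 d, with the window asked for running from 3 d to 4.8 d, on the ground that “Peak ring in absolute terms scales roughly with activator”. It rests on the same runs and the same scaling as my reckoning, so their nearness is no check.

The flask reaches 17.1 % of ring at 4.30 d, with the window asked for running from 3.33 d to 5.50 d, so the forecast held within its margins.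

    solid substrate ⇌ starting material, rate k1*(cs1 - [starting material]) while solid is left; crystals form when [starting material] > cs1 (solubility = 17.0 mM, k = 5.70 × 10⁻⁴ min⁻¹)
    capture agent + activated form → trapped intermediate (k = 0.0250 M⁻¹ min⁻¹)
    ring → over-reaction product (k = 4.20 × 10⁻⁴ min⁻¹)
    activated form → ring (k = 0.00230 min⁻¹)
    starting material + activated form → open dimer (k = 0.0240 M⁻¹ min⁻¹)
    starting material + activator → activated form (k = 0.0160 M⁻¹ min⁻¹)

At the best time the flask still holds 82.3 % of its capture agent, whose reaction moves the highest ring very little. The ring yield per activator of this flask is 0.171, higher than the 0.135 read from the runs. Applied to a neighbour flask charged with 0.030 M of activator, it gives 10.3 % of ring, and that neighbour holds 11.4 % at its best.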